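**Plan**

1. Locants: the decalin is numbered as a naphthalene (C1 carries the side chain, C2 the exocyclic alkylidene, C3 a methyl, C4a/C8a the ring fusion, C6 and C8 methyls, C7 the ketone); the exocyclic carbons are Ca (=CH) and Cb (carbinol); the side chain is C1′–C7′ counted from the ring.
2. Cuts, in retrosynthetic order: the C7′ ester and the Cb silyl ether; the C5′=C6′ enoate (Wittig); the C1–C1′ bond between ring and side chain (anti-SN2′ with an alkenylcopper); the C2–Ca bond (Ni/Cr coupling with a lactaldehyde); the cis-decalin (enantioselective Diels–Alder reaction, then a 1,3-enone transposition).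
3. Enabling feature: C1 is allylic to the exocyclic C2=Ca bond, and Ca carries the Cb carbinol. The array C1–C2=Ca–Cb(O) is the allylic transposition product of a ring diene (C1=C2, C3=C4) that bears a leaving group on Ca.
4. Forward order: rings A and B together by cycloaddition, then enone transposition, 2-triflyloxy-1,3-diene, Ca carbinol and picolinate. The side-chain iodide is made separately by carboalumination, Wittig and Sharpless epoxidation. Union, then ketone unmasking with C6/C8 equilibration, enoate, deprotection.
5. Stereochemistry: C4a/C8a from the catalyst-controlled cycloaddition; Cb from (R)-lactate; Ca (a relay centre) by Felkin–Anh addition; C1 and the E exocyclic alkene by anti-SN2′ chirality transfer from Ca; C3′/C4′ from Sharpless epoxidation with L-tartrate; C6 and C8 by thermodynamic equilibration once C1 is substituted.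

Key step: step 18

Remark on the chemistry: the sense of induction in step 3 is assumed from the usual enone–oxazaborolidinium model; both catalyst antipodes are available, so the (4aS,8aR) adduct 5 is taken as accessible.
Remark on the chemistry: C8 is carried in the configuration that the endo cycloaddition gives (methyl syn to C1) and C6 stays masked in the silyl enol ether; both are brought to the natural configuration in step 19.

Step 1
Reactants: 1 4-methoxy-2-methylphenol
Product: 2 4,4-dimethoxy-2-methylcyclohexa-2,5-dien-1-one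
Conditions: PhI(OAc)2, MeOH, 0 °C to rt
Reagents that add atoms: methanol, CO
Why: Oxidative dearomatisation of a p-methoxyphenol with a hypervalent iodine reagent, with methanol captured at C4, should give the p-quinone monoketal.

Step 2
Reactants: 3 2-methylpent-1-en-3-one
Product: 4 (Z)-2-silyloxy diene (TIPS dienol ether)
Conditions: TIPSOTf, Et3N, CH2Cl2, 0 °C
Reagents that add atoms: triisopropylsilyl triflate, CC(C)[Si](OS(=O)(=O)C(F)(F)F)(C(C)C)C(C)C
Why: Soft enolisation of the ethyl ketone (silyl triflate and amine) should give the (Z)-silyl enol ether, which is a 2-silyloxy-1,3-diene with its methyl group in the outside position.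

Step 3
Reactants: 2 4,4-dimethoxy-2-methylcyclohexa-2,5-dien-1-one; 4 (Z)-2-silyloxy diene
Product: 5 cis-fused Diels–Alder adduct (C4 enone with C1 ketal)
Conditions: chiral oxazaborolidinium triflimide [(S)-diphenylprolinol/o-tolylboron oxazaborolidine·Tf2NH, 20 mol %], CH2Cl2, −78 to −40 °C
Reagents that add atoms: none
Why: Catalytic enantioselective Diels–Alder reaction of a 1,4-quinone monoketal: the diene adds to the unsubstituted enone C=C with its enol-ether terminus (future C8) at the β-carbon next to the ketal, suprafacial addition gives the cis ring fusion (C4a, C8a) in the absolute sense set by the chiral Lewis acid, and the endo rule places the C8 methyl syn to C1.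

Step 4
Reactants: 5 cis-fused Diels–Alder adduct
Product: 6 2,3-epoxy ketone
Conditions: t-BuOOH, DBU, CH2Cl2, 0 °C
Reagents that add atoms: tert-butyl hydroperoxide, CC(C)(C)OO
Why: Weitz–Scheffer (nucleophilic) epoxidation of the enone should occur from the convex face; the face is not critical because the carbinol centre that derives from it is oxidised in step 6.

Step 5
Reactants: 6 2,3-epoxy ketone
Product: 7 transposed allylic alcohol (C2–OH, C3=C4)
Conditions: N2H4·H2O, AcOH (cat.), MeOH, 0 °C to rt
Reagents that add atoms: none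
Why: Wharton transposition: the hydrazone of the α,β-epoxy ketone fragments with loss of N2, which moves the oxygen from C4 to C2 and the alkene to C3=C4.

Step 6
Reactants: 7 transposed allylic alcohol
Product: 8 α-ketal enone (C2 ketone, C1 dimethyl ketal)
Conditions: Dess–Martin periodinane, NaHCO3, CH2Cl2, rt
Reagents that add atoms: none
Why: Dess–Martin oxidation of the secondary allylic alcohol should give the 1,3-transposed enone without touching the silyl enol ether.

Step 7
Reactants: 8 α-ketal enone
Product: 9 cis-decalin enone (C2 ketone, C1 methylene)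
Conditions: SmI2 (5 equiv), THF/MeOH, −78 to 0 °C
Reagents that add atoms: none
Why: SmI2 reduction of an α,α-dialkoxy ketone (ketyl formation and β-elimination of methoxide, twice) should remove both methoxy groups and leave the C1 methylene.

Step 8
Reactants: 9 cis-decalin enone
Product: 10 2-triflyloxy-1,3-diene (dienyl triflate)
Conditions: LDA, THF, −78 °C; then PhNTf2, −78 to 0 °C
Reagents that add atoms: N-phenylbis(trifluoromethanesulfonimide), O=S(=O)(N(c1ccccc1)S(=O)(=O)C(F)(F)F)C(F)(F)F
Why: Kinetic α′-deprotonation of the enone (C1 is the only α′ position) and O-triflation of the cross-conjugated dienolate should give the ring diene with the triflate on C2.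

Step 9
Reactants: 11 methyl (R)-lactate
Product: 12 methyl (R)-2-(tert-butyldimethylsilyloxy)propanoate
Conditions: TBSCl, imidazole, DMF, rt
Reagents that add atoms: tert-butyldimethylsilyl chloride, CC(C)(C)[Si](C)(C)Cl
Why: Standard silylation of the secondary alcohol; the stereocentre (future Cb) is not involved.

Step 10
Reactants: 12 methyl (R)-2-(tert-butyldimethylsilyloxy)propanoate
Product: 13 (R)-2-(tert-butyldimethylsilyloxy)propanal
Conditions: DIBAL-H, CH2Cl2, −78 °C
Reagents that add atoms: none
Why: Partial reduction of the ester stops at the aldehyde because the tetrahedral aluminate is stable at −78 °C; the α-centre is not epimerised under these conditions.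

Step 11
Reactants: 10 dienyl triflate; 13 (R)-2-(tert-butyldimethylsilyloxy)propanal
Product: 14 dienyl carbinol (Ca–OH, Cb–OTBS)
Conditions: CrCl2 (5 equiv), NiCl2 (1 mol %), DMF, rt
Reagents that add atoms: none
Why: Nozaki–Hiyama–Kishi coupling: the alkenylchromium formed from the triflate adds only to the aldehyde, and Felkin–Anh (non-chelation) addition to the α-silyloxy aldehyde should set Ca as S, anti to the Cb silyl ether.

Step 12
Reactants: 14 dienyl carbinol
Product: 15 dienyl picolinate
Conditions: picolinic acid, DCC, DMAP, CH2Cl2, rt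
Reagents that add atoms: picolinic acid, OC(=O)c1ccccn1
Why: Steglich esterification installs the chelating 2-pyridinecarboxylate leaving group on Ca without touching the stereocentre.

Step 13
Reactants: 16 prop-2-yn-1-ol
Product: 17 (E)-3-iodo-2-methylprop-2-en-1-ol
Conditions: AlMe3, Cp2ZrCl2 (25 mol %), CH2Cl2, 0 °C to rt; then I2, THF, −30 °C
Reagents that add atoms: trimethylaluminium, C[Al](C)C; iodine, II
Why: Zirconium-catalysed (Negishi) carboalumination adds methyl and aluminium syn across the alkyne, and iododealumination with retention gives the E iodoalkene.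

Step 14
Reactants: 17 (E)-3-iodo-2-methylprop-2-en-1-ol
Product: 19 ethyl (2E,4E)-5-iodo-2,4-dimethylpenta-2,4-dienoate, via (E)-3-iodo-2-methylprop-2-enal 18 (not isolated)
Conditions: MnO2, Ph3P=C(CH3)CO2Et, CH2Cl2, rt to 40 °C
Reagents that add atoms: ethyl 2-(triphenylphosphoranylidene)propanoate, CCOC(=O)C(C)=P(c1ccccc1)(c1ccccc1)c1ccccc1
Why: Tandem allylic oxidation and Wittig olefination traps the volatile enal in situ; the stabilised α-methyl ylide should give the E trisubstituted enoate.

Step 15
Reactants: 19 ethyl (2E,4E)-5-iodo-2,4-dimethylpenta-2,4-dienoate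
Product: 20 (2E,4E)-5-iodo-2,4-dimethylpenta-2,4-dien-1-ol
Conditions: DIBAL-H, CH2Cl2, −78 °C
Reagents that add atoms: none
Why: 1,2-Reduction of the conjugated ester with DIBAL-H gives the allylic alcohol and leaves the iodoalkene intact.

Step 16
Reactants: 20 (2E,4E)-5-iodo-2,4-dimethylpenta-2,4-dien-1-ol
Product: 21 (2S,3S)-epoxy alcohol
Conditions: Ti(O-i-Pr)4 (10 mol %), L-(+)-diethyl tartrate (12 mol %), t-BuOOH, 4 Å MS, CH2Cl2, −20 °C
Reagents that add atoms: tert-butyl hydroperoxide, CC(C)(C)OO
Why: Sharpless asymmetric epoxidation acts only on the allylic-alcohol alkene, and L-(+)-tartrate should deliver the (2S,3S)-epoxide of this (E)-2-methyl allylic alcohol, which sets C3′ and C4′ of the target.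

Step 17
Reactants: 21 (2S,3S)-epoxy alcohol
Product: 22 alkenyl iodide (TES ether)
Conditions: TESCl, imidazole, CH2Cl2, 0 °C
Reagents that add atoms: chlorotriethylsilane, CC[Si](Cl)(CC)CC
Why: Silylation masks the primary alcohol as an ether that survives organolithium and organocopper chemistry and can later be removed in the presence of a secondary TBS ether.

Step 18
Reactants: 22 alkenyl iodide (TES ether); 15 dienyl picolinate
Product: 26 coupled ring/exocyclic diene (fully protected), via alkenyllithium 23 (not isolated), via alkenylmagnesium bromide 24 (not isolated), via alkenylcopper reagent 25 (not isolated)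
Conditions: 22 (1.5 equiv), t-BuLi (3.0 equiv), Et2O, −78 °C; MgBr2·OEt2; CuBr·SMe2, THF, −40 °C; then 15, −40 to 0 °C; aq NH4Cl
Reagents that add atoms: none
Why: Iodine–lithium exchange and Li→Mg→Cu transmetalation give an alkenylcopper reagent; Mg(II) is chelated by the pyridyl nitrogen and carbonyl oxygen of the picolinate, copper adds oxidatively at the ring carbon C1 anti to the leaving group, and reductive elimination forms C1–C1′ while the C1=C2 alkene moves out of the ring to C2=Ca. The closest known reaction type is the anti-SN2′ allylic substitution of secondary allylic picolinates with aryl- and alkenylcopper reagents prepared from Grignard reagents. No ring is closed; the step joins the two fragments and converts the ring diene into the ring/exocyclic diene of the target. C1 is controlled by the Ca stereocentre: in the reactive conformer Ca–H lies in the diene plane beside the C3 methyl (A1,3 strain), the C–O bond points to the concave face where ring B sits, and copper enters from the open convex face, which is also the face the bicycle itself prefers (matched case). The same conformer fixes the new trisubstituted alkene as E (Cb syn to C1), and Cb passes through untouched. The step needs γ- over α-selectivity, which the picolinate/Mg activation and the branched Ca centre should secure, and it needs the reagent to spare its own trisubstituted epoxide and the silyl enol ether, which a neutral alkenylcopper should do at −40 to 0 °C; the C3=C4 alkene is cross-conjugated and cannot relay an SN2″ attack.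

Step 19
Reactants: 26 coupled ring/exocyclic diene (fully protected)
Product: 28 keto alcohol with natural C6 and C8 configuration, via C6/C8-unequilibrated ketone 27 (not isolated)
Conditions: HF·pyridine, pyridine, THF, 0 °C; then DBU, PhMe, 40 °C
Reagents that add atoms: none
Why: Buffered fluoride cleaves the primary TES ether and the TIPS enol ether but should spare the secondary TBS ether; DBU then equilibrates both α-centres of the ketone, and because A1,3 strain between Cb and C1 holds the side chain pseudo-axial and so fixes the cis-decalin conformer, only the natural C6/C8 configuration has both methyl groups equatorial, so the C8 epimer from step 3 and the C6 mixture from protonation should funnel into one isomer.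

Step 20
Reactants: 28 keto alcohol
Product: 30 methyl (E)-enoate, via epoxy aldehyde 29 (not isolated)
Conditions: Dess–Martin periodinane, NaHCO3, CH2Cl2, 0 °C; then Ph3P=CHCO2Me, rt
Reagents that add atoms: methyl (triphenylphosphoranylidene)acetate, COC(=O)C=P(c1ccccc1)(c1ccccc1)c1ccccc1
Why: Oxidation gives an α-epoxy aldehyde that has no α-hydrogen, and the stabilised Wittig ylide reacts with it E-selectively and leaves the hindered C7 ketone alone.

Step 21
Reactants: 30 methyl (E)-enoate
Product: 31 hydroxy methyl ester
Conditions: TBAF, AcOH, THF, 0 °C to rt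
Reagents that add atoms: none
Why: Buffered fluoride removes the allylic TBS ether on Cb; the buffer protects the γ,δ-epoxy enoate and the ketone α-centres from base.

Step 22
Reactants: 31 hydroxy methyl ester
Product: 32 CNP0414188.1 (target acid)
Conditions: Me3SnOH, ClCH2CH2Cl, 70 °C; aq KHSO4
Reagents that add atoms: trimethyltin hydroxide, C[Sn](C)(C)O
Why: Trimethyltin hydroxide cleaves methyl esters under near-neutral conditions, which should leave the vinyl epoxide, the allylic alcohol and the two epimerisable α-centres unchanged.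

**Compound list**

1 | 4-methoxy-2-methylphenol | COc1ccc(O)c(C)c1 | starting material
2 | 4,4-dimethoxy-2-methylcyclohexa-2,5-dien-1-one | COC1(OC)C=CC(=O)C(C)=C1 | intermediate
3 | 2-methylpent-1-en-3-one | CCC(=O)C(C)=C | starting material
4 | (Z)-triisopropyl[(2-methylpenta-1,3-dien-3-yl)oxy]silane | C=C(C)/C(O[Si](C(C)C)(C(C)C)C(C)C)=C/C | intermediate
5 | (4aS,8S,8aR)-1,1-dimethoxy-3,6,8-trimethyl-7-(triisopropylsilyloxy)-4a,5,8,8a-tetrahydronaphthalen-4(1H)-one (target locants; cis-fused; 8-methyl syn to C1) | CC1=CC(OC)(OC)[C@@H]2[C@H](C)C(O[Si](C(C)C)(C(C)C)C(C)C)=C(C)C[C@@H]2C1=O | intermediate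
6 | 2,3-epoxide of 5, oxygen on the face opposite ring B | C[C@]12O[C@H]1C(OC)(OC)[C@@H]3[C@H](C)C(O[Si](C(C)C)(C(C)C)C(C)C)=C(C)C[C@@H]3C2=O | intermediate
7 | 1,1-dimethoxy-3,6,8-trimethyl-7-(triisopropylsilyloxy)-1,2,4a,5,8,8a-hexahydronaphthalen-2-ol (C3=C4 alkene; ring carbons as in 5; 2-OH on the face opposite ring B) | CC1=C[C@H]2CC(C)=C(O[Si](C(C)C)(C(C)C)C(C)C)[C@@H](C)[C@H]2C(OC)(OC)[C@@H]1O | intermediate
8 | (4aR,8S,8aS)-1,1-dimethoxy-3,6,8-trimethyl-7-(triisopropylsilyloxy)-4a,5,8,8a-tetrahydronaphthalen-2(1H)-one | CC1=C[C@H]2CC(C)=C(O[Si](C(C)C)(C(C)C)C(C)C)[C@@H](C)[C@H]2C(OC)(OC)C1=O | intermediate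
9 | (4aS,8S,8aS)-3,6,8-trimethyl-7-(triisopropylsilyloxy)-4a,5,8,8a-tetrahydronaphthalen-2(1H)-one | CC1=C[C@H]2CC(C)=C(O[Si](C(C)C)(C(C)C)C(C)C)[C@@H](C)[C@H]2CC1=O | intermediate
10 | 3,6,8-trimethyl-7-(triisopropylsilyloxy)-4a,5,8,8a-tetrahydronaphthalen-2-yl triflate (C1=C2 and C3=C4 diene; ring carbons as in 9) | CC1=C[C@H]2CC(C)=C(O[Si](C(C)C)(C(C)C)C(C)C)[C@@H](C)[C@H]2C=C1OS(=O)(=O)C(F)(F)F | intermediate
11 | methyl (R)-lactate | C[C@@H](O)C(=O)OC | starting material
12 | methyl (R)-2-(tert-butyldimethylsilyloxy)propanoate | C[C@@H](O[Si](C)(C)C(C)(C)C)C(=O)OC | intermediate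
13 | (R)-2-(tert-butyldimethylsilyloxy)propanal | C[C@@H](O[Si](C)(C)C(C)(C)C)C=O | intermediate
14 | (1S,2R)-2-(tert-butyldimethylsilyloxy)-1-[the dienyl ring of 10 attached through C2]propan-1-ol | CC1=C[C@H]2CC(C)=C(O[Si](C(C)C)(C(C)C)C(C)C)[C@@H](C)[C@H]2C=C1[C@H](O)[C@@H](C)O[Si](C)(C)C(C)(C)C | intermediate
15 | pyridine-2-carboxylate (picolinate) of 14 | CC1=C[C@H]2CC(C)=C(O[Si](C(C)C)(C(C)C)C(C)C)[C@@H](C)[C@H]2C=C1[C@H](OC(=O)c1ccccn1)[C@@H](C)O[Si](C)(C)C(C)(C)C | intermediate
16 | prop-2-yn-1-ol | C#CCO | starting material
17 | (E)-3-iodo-2-methylprop-2-en-1-ol | OC/C(C)=C/I | intermediate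
18 | (E)-3-iodo-2-methylprop-2-enal | O=C/C(C)=C/I | intermediate
19 | ethyl (2E,4E)-5-iodo-2,4-dimethylpenta-2,4-dienoate | CCOC(=O)/C(C)=C/C(C)=C/I | intermediate
20 | (2E,4E)-5-iodo-2,4-dimethylpenta-2,4-dien-1-ol | OC/C(C)=C/C(C)=C/I | intermediate
21 | [(2S,3S)-3-[(E)-1-iodoprop-1-en-2-yl]-2-methyloxiran-2-yl]methanol | I/C=C(\C)[C@@H]1O[C@@]1(C)CO | intermediate
22 | triethylsilyl ether of 21 | I/C=C(\C)[C@@H]1O[C@@]1(C)CO[Si](CC)(CC)CC | intermediate
23 | alkenyllithium from 22 (Li in place of I) | [Li]/C=C(\C)[C@@H]1O[C@@]1(C)CO[Si](CC)(CC)CC | intermediate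
24 | alkenylmagnesium bromide from 23 | Br[Mg]/C=C(\C)[C@@H]1O[C@@]1(C)CO[Si](CC)(CC)CC | intermediate
25 | alkenylcopper(I) reagent from 24 (as its MgBr2 complex) | [Cu]/C=C(\C)[C@@H]1O[C@@]1(C)CO[Si](CC)(CC)CC | intermediate
26 | coupling product: C1 side chain syn to 8a-H, (E)-C2=Ca, Cb–OTBS, C6=C7 TIPS enol ether, 8-methyl syn to C1, primary TES ether | CC1=C[C@H]2CC(C)=C(O[Si](C(C)C)(C(C)C)C(C)C)[C@@H](C)[C@H]2[C@H](/C=C(\C)[C@@H]3O[C@@]3(C)CO[Si](CC)(CC)CC)/C1=C\[C@@H](C)O[Si](C)(C)C(C)(C)C | intermediate
27 | C7 ketone with free primary alcohol, 8-epi, C6 as formed on protonation (not defined) | CC1=C[C@H]2CC(C)C(=O)[C@@H](C)[C@H]2[C@H](/C=C(\C)[C@@H]3O[C@@]3(C)CO)/C1=C\[C@@H](C)O[Si](C)(C)C(C)(C)C | intermediate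
28 | keto alcohol with the ring configuration of the target (Cb–OTBS, C5′ primary alcohol) | CC1=C[C@H]2C[C@H](C)C(=O)[C@H](C)[C@H]2[C@H](/C=C(\C)[C@@H]3O[C@@]3(C)CO)/C1=C\[C@@H](C)O[Si](C)(C)C(C)(C)C | intermediate
29 | epoxy aldehyde from 28 | CC1=C[C@H]2C[C@H](C)C(=O)[C@H](C)[C@H]2[C@H](/C=C(\C)[C@@H]3O[C@@]3(C)C=O)/C1=C\[C@@H](C)O[Si](C)(C)C(C)(C)C | intermediate
30 | methyl ester and Cb TBS ether of the target | CC1=C[C@H]2C[C@H](C)C(=O)[C@H](C)[C@H]2[C@H](/C=C(\C)[C@@H]3O[C@@]3(C)/C=C/C(=O)OC)/C1=C\[C@@H](C)O[Si](C)(C)C(C)(C)C | intermediate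
31 | methyl ester of the target | CC1=C[C@H]2C[C@H](C)C(=O)[C@H](C)[C@H]2[C@H](/C=C(\C)[C@@H]3O[C@@]3(C)/C=C/C(=O)OC)/C1=C\[C@@H](C)O | intermediate
32 | CNP0414188.1 | CC1=C[C@H]2C[C@H](C)C(=O)[C@H](C)[C@H]2[C@H](/C=C(\C)[C@@H]2O[C@@]2(C)/C=C/C(=O)O)/C1=C\[C@@H](C)O | target

**Count**

Total steps: 22. Longest linear sequence: 14 steps (2, 3–8, 11, 12, 18–22).

**Steps most likely to fail**

Step 3. The cycloaddition may stall or lose facial and endo control, because the diene terminus carries a methyl group and the reacting β-carbon of the dienophile sits next to the quaternary ketal carbon. The fallback sets out from 4 and comes back at 8. Commercial 2-methoxy-6-methylphenol is oxidised (PhI(OAc)2, MeOH, 0 °C) in the presence of excess 4 to the masked o-benzoquinone 6,6-dimethoxy-2-methylcyclohexa-2,4-dien-1-one F1. Its C4=C5 bond takes up the diene in a thermal Diels–Alder reaction of the kind known for masked o-benzoquinones and 1,3-dienes; the enol-ether terminus again bonds to the carbon next to the ketal. This gives 8 directly as the racemate, and the mirror image of 8 F2 is removed by preparative chromatography on a chiral stationary phase. Steps 1 and 3–6 are then not needed.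

Step 18. The stoichiometric alkenylcopper may decompose before it couples, or substitution may leak to the α-carbon (Ca). The fallback sets out from 14 and 22 and comes back at 26. Alcohol 14 is converted (ClP(O)(OEt)2, DMAP, pyridine) into the allylic diethyl phosphate F3. Alkenyllithium 23 is quenched with i-PrOB(pin) to give the alkenyl pinacolboronate F4. F3 and F4 are then joined by NHC–copper-catalysed SN2′ allylic substitution (IMes·CuCl, NaOMe, THF), a catalytic anti-selective alkenylation with an alkenylboron reagent that avoids the preformed copper reagent.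

Step 11. Facial selectivity in the addition to the α-silyloxy aldehyde may be poor, giving a mixture of Ca epimers. The fallback sets out from 14 (as the epimer mixture) and comes back at 14. Dess–Martin oxidation gives the dienyl ketone F5, and Corey–Bakshi–Shibata reduction (catecholborane, catalyst enantiomer chosen for the (S)-carbinol) then sets Ca under reagent control instead of substrate control.

**Further compounds**

F1 | step 3 | 6,6-dimethoxy-2-methylcyclohexa-2,4-dien-1-one | COC1(OC)C=CC=C(C)C1=O
F2 | step 3 | mirror image of 8 | CC1=C[C@@H]2CC(C)=C(O[Si](C(C)C)(C(C)C)C(C)C)[C@H](C)[C@@H]2C(OC)(OC)C1=O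
F3 | step 18 | diethyl phosphate of 14 | CC1=C[C@H]2CC(C)=C(O[Si](C(C)C)(C(C)C)C(C)C)[C@@H](C)[C@H]2C=C1[C@H](OP(=O)(OCC)OCC)[C@@H](C)O[Si](C)(C)C(C)(C)C
F4 | step 18 | alkenyl pinacolboronate corresponding to 22 | CC1(C)OB(/C=C(\C)[C@@H]2O[C@@]2(C)CO[Si](CC)(CC)CC)OC1(C)C
F5 | step 11 | dienyl ketone from 14 (Ca=O) | CC1=C[C@H]2CC(C)=C(O[Si](C(C)C)(C(C)C)C(C)C)[C@@H](C)[C@H]2C=C1C(=O)[C@@H](C)O[Si](C)(C)C(C)(C)C
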